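**Strategy.** The target is the head-to-tail dimer of one vinylarene, 7-methoxy-2,2-dimethyl-6-vinyl-2H-chromene. It is cut at the styrene C=C bond (cross-metathesis) and at the benzylic C–CH=CH2 bond (asymmetric hydrovinylation), so that both halves come from one 6-chlorochromene. Everything rests on how the pyran ring (O1, C2, C3, C4, C4a, C8a) is made: a five-membered 2,2-dimethylbenzofuran-3(2H)-one takes up one carbon from dibromomethane and expands through a β-oxido carbenoid to a chromenyl enolate, trapped as its triflate. The step exploits the quaternary C2 next to O1: the ketone cannot enolise, and after insertion the enol double bond can only lie at C3=C4, the alkene of the target ring.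

Key step: step 2

Remark: compounds 1, 2, 5, 11 and 13 are taken as purchased; the sense of induction in step 5 is assumed to be selectable through the choice of ligand enantiomer.

Step 1
Reactants: 1 1-chloro-2,4-dimethoxybenzene; 2 2-bromo-2-methylpropanoyl bromide
Product: 4 5-chloro-6-methoxy-2,2-dimethylbenzofuran-3(2H)-one, via bromoketone phenol 3 (not isolated)
Conditions: (i) AlCl3, ClCH2CH2Cl, 0 °C to 40 °C; (ii) crude 3, K2CO3, acetone, 50 °C
Reagents that add atoms: 2-bromo-2-methylpropanoyl bromide (compound 2), CC(C)(Br)C(=O)Br
Why: Friedel–Crafts acylation at the only unhindered doubly activated position (para to one methoxy group, ortho to the other), chelation-controlled AlCl3 cleavage of the methyl ether ortho to the new ketone and base-mediated 5-exo-tet displacement of the tertiary α-bromide by the phenoxide (the classical benzofuran-3(2H)-one synthesis) should give 4, the only ring carbon open to a competing Nazarov-type closure being meta to both oxygens and deactivated.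

Step 2
Reactants: 4 5-chloro-6-methoxy-2,2-dimethylbenzofuran-3(2H)-one; 5 dibromomethane
Product: 9 6-chloro-7-methoxy-2,2-dimethyl-2H-chromen-3-yl trifluoromethanesulfonate, via lithium dibromomethyl carbinolate 6 (not isolated), via lithium β-oxido carbenoid 7 (not isolated), via lithium chromen-3-olate 8 (not isolated)
Conditions: CH2Br2, LiN(i-Pr)2, THF, −78 °C; n-BuLi (2.2 equiv), −95 °C to 0 °C; PhNTf2 (2 equiv), −78 °C to rt
Reagents that add atoms: dibromomethane (compound 5), BrCBr; N-phenylbis(trifluoromethanesulfonimide), O=S(=O)(N(c1ccccc1)S(=O)(=O)C(F)(F)F)C(F)(F)F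
Why: LiCHBr2 (from CH2Br2 and LiN(i-Pr)2) adds to the non-enolisable ketone 4, and bromine–lithium exchange on alkoxide 6 gives the β-oxido carbenoid 7, in which the electron-rich aryl carbon C3a shifts from the carbinol carbon to the carbenoid carbon with loss of LiBr, so that the five-membered ring (O1, C2, C3, C3a, C7a) becomes the six-membered ring of enolate 8, which PhNTf2 sulfonylates on oxygen. The closest known reaction type is the β-oxido carbenoid one-carbon ring expansion of cyclic ketones with dibromomethyllithium, joined to the standard triflation of a lithium enolate. No ring is closed from an open chain: the existing ring grows by a 1,2-shift of one of its bonds, and the inserted carbon becomes C4 of the chromene. No stereocenter is kept, since the carbinol and carbenoid carbons of 6 and 7 are racemic and both end up sp2. The step needs halogen–metal exchange at the CHBr2 group to outrun attack on the aryl chloride or ring lithiation, which the very fast exchange of geminal dibromides at −95 °C secures, while the second equivalent of n-BuLi turns the amine back into amide so that no proton source quenches 7. Which ring bond shifts does not matter in the end: migration of C2 in place of the aryl carbon would put the triflate on C4 of the same 2H-chromene, and step 3 removes it either way, because the quaternary C2 allows an enol double bond only at C3=C4.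

Step 3
Reactants: 9 6-chloro-7-methoxy-2,2-dimethyl-2H-chromen-3-yl trifluoromethanesulfonate
Product: 10 6-chloro-7-methoxy-2,2-dimethyl-2H-chromene
Conditions: Pd(OAc)2 (cat.), PPh3, HCO2H, Et3N, DMF, 60 °C
Reagents that add atoms: none
Why: Palladium-catalysed formate reduction of an enol triflate, in which zerovalent palladium inserts into the C–OTf bond, formate delivers hydride with loss of CO2 and reductive elimination leaves the C3–H bond, while the electron-rich aryl chloride should not undergo oxidative addition with PPh3 as ligand at this temperature.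

Step 4
Reactants: 10 6-chloro-7-methoxy-2,2-dimethyl-2H-chromene; 11 vinylboronic acid pinacol ester
Product: 12 7-methoxy-2,2-dimethyl-6-vinyl-2H-chromene
Conditions: Pd(OAc)2 (cat.), SPhos, K3PO4, 1,4-dioxane/H2O, 90 °C
Reagents that add atoms: vinylboronic acid pinacol ester (compound 11), C=CB1OC(C)(C)C(C)(C)O1
Why: Suzuki–Miyaura coupling of an electron-rich ortho-substituted aryl chloride, for which the bulky electron-rich biaryl phosphine SPhos makes oxidative addition feasible, with a vinylboronate under basic conditions that leave the acid-sensitive vinylarene and the chromene double bond untouched.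

Step 5
Reactants: 12 7-methoxy-2,2-dimethyl-6-vinyl-2H-chromene; 13 ethylene
Product: 14 (S)-6-(but-3-en-2-yl)-7-methoxy-2,2-dimethyl-2H-chromene
Conditions: [(η3-C3H5)NiBr]2 (cat.), binaphthol-derived bis(1-phenylethyl)phosphoramidite (the enantiomer leading to S), NaB[3,5-(CF3)2C6H3]4, ethylene (1 atm), CH2Cl2, −70 °C
Reagents that add atoms: ethylene (compound 13), C=C
Why: Nickel-catalysed asymmetric hydrovinylation, in which a cationic nickel hydride adds to the vinyl group to give an η3-benzylic nickel species, ethylene inserts and β-hydride elimination releases the 3-arylbut-1-ene, the stereocenter being set under catalyst control by the chiral phosphoramidite (its mirror image is used if induction on this substrate runs the other way), while the hindered 1,2-disubstituted C3=C4 bond of the chromene should stay out of the cycle.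

Step 6
Reactants: 14 (S)-6-(but-3-en-2-yl)-7-methoxy-2,2-dimethyl-2H-chromene; 12 7-methoxy-2,2-dimethyl-6-vinyl-2H-chromene (3 equiv)
Product: 15 6-[(1E,3S)-3-(7-methoxy-2,2-dimethyl-2H-chromen-6-yl)but-1-en-1-yl]-7-methoxy-2,2-dimethyl-2H-chromene
Conditions: second-generation Hoveyda–Grubbs catalyst (cat.), 1,4-benzoquinone (cat.), CH2Cl2, 40 °C
Reagents that add atoms: none
Why: Olefin cross-metathesis of two monosubstituted alkenes under thermodynamic control should give the E-styrene with loss of ethylene, the stereocenter not being involved, benzoquinone suppressing ruthenium-hydride double-bond migration and the chromene double bonds beside the quaternary C2 centres being too hindered for productive metathesis.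

**Compound list**
1 | 1-chloro-2,4-dimethoxybenzene | COc1ccc(Cl)c(OC)c1 | starting material
2 | 2-bromo-2-methylpropanoyl bromide | CC(C)(Br)C(=O)Br | starting material
3 | 2-bromo-1-(5-chloro-2-hydroxy-4-methoxyphenyl)-2-methylpropan-1-one (not isolated) | COc1cc(O)c(cc1Cl)C(=O)C(C)(C)Br | intermediate
4 | 5-chloro-6-methoxy-2,2-dimethylbenzofuran-3(2H)-one | COc1cc2OC(C)(C)C(=O)c2cc1Cl | intermediate
5 | dibromomethane | BrCBr | starting material
6 | lithium 5-chloro-3-(dibromomethyl)-6-methoxy-2,2-dimethyl-2,3-dihydrobenzofuran-3-olate (racemic, not isolated) | [Li+].[O-]C1(C(Br)Br)c2cc(Cl)c(OC)cc2OC1(C)C | intermediate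
7 | lithium 3-[bromo(lithio)methyl]-5-chloro-6-methoxy-2,2-dimethyl-2,3-dihydrobenzofuran-3-olate, the β-oxido carbenoid (not isolated) | [Li+].[O-]C1(C([Li])Br)c2cc(Cl)c(OC)cc2OC1(C)C | intermediate
8 | lithium 6-chloro-7-methoxy-2,2-dimethyl-2H-chromen-3-olate (not isolated) | [Li+].[O-]C1=Cc2cc(Cl)c(OC)cc2OC1(C)C | intermediate
9 | 6-chloro-7-methoxy-2,2-dimethyl-2H-chromen-3-yl trifluoromethanesulfonate | COc1cc2OC(C)(C)C(OS(=O)(=O)C(F)(F)F)=Cc2cc1Cl | intermediate
10 | 6-chloro-7-methoxy-2,2-dimethyl-2H-chromene | COc1cc2OC(C)(C)C=Cc2cc1Cl | intermediate
11 | vinylboronic acid pinacol ester (4,4,5,5-tetramethyl-2-vinyl-1,3,2-dioxaborolane) | C=CB1OC(C)(C)C(C)(C)O1 | starting material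
12 | 7-methoxy-2,2-dimethyl-6-vinyl-2H-chromene | COc1cc2OC(C)(C)C=Cc2cc1C=C | intermediate
13 | ethylene | C=C | starting material
14 | (S)-6-(but-3-en-2-yl)-7-methoxy-2,2-dimethyl-2H-chromene | C=C[C@H](C)c1cc2C=CC(C)(C)Oc2cc1OC | intermediate
15 | 6-[(1E,3S)-3-(7-methoxy-2,2-dimethyl-2H-chromen-6-yl)but-1-en-1-yl]-7-methoxy-2,2-dimethyl-2H-chromene | COc1cc2c(cc1/C=C/[C@H](C)c1cc3c(cc1OC)OC(C)(C)C=C3)C=CC(C)(C)O2 | target

Total step count: 6. Longest linear sequence: 6 (steps 1 to 6; compound 12 is used in step 5 and again in step 6).

**Steps most likely to fail**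

Step 2. The addition of LiCHBr2 to the hindered, donor-substituted ketone may be slow or reversible, and the carbenoid may be protonated or lose LiBr by α-elimination before the 1,2-shift. The fallback sets out from 4 and comes back at 10; it keeps the one-carbon ring expansion but does it oxidatively. Wittig methylenation of 4 (Ph3P=CH2, THF, reflux) would give 5-chloro-6-methoxy-2,2-dimethyl-3-methylene-2,3-dihydrobenzofuran F1. [Hydroxy(tosyloxy)iodo]benzene in 95% methanol (trivalent-iodine ring expansion of an exocyclic styrene by aryl shift) should give, after acidic work-up, 6-chloro-7-methoxy-2,2-dimethylchroman-3-one F2. NaBH4 in MeOH would give racemic 6-chloro-7-methoxy-2,2-dimethylchroman-3-ol F3, and MsCl/Et3N its ester 6-chloro-7-methoxy-2,2-dimethylchroman-3-yl methanesulfonate F4. E2 elimination with DBU in toluene at 100 °C, for which only the C4 hydrogens are available, returns to 10.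

Step 5. The cationic nickel hydride may dimerise or oligomerise the electron-rich vinylarene instead of inserting ethylene, coordination of the ortho-methoxy group may erode facial selectivity, and the product may isomerise into conjugation on warming. The fallback sets out from 12 and comes back at 14. Copper-hydride hydroboration of 12 (Cu(OAc)2 cat., DTBM-SEGPHOS, pinacolborane, THF) should give, under catalyst control, (R)-2-[1-(7-methoxy-2,2-dimethyl-2H-chromen-6-yl)ethyl]-4,4,5,5-tetramethyl-1,3,2-dioxaborolane F5. Zweifel olefination (vinylmagnesium bromide in THF/DMSO, then I2, then NaOMe) replaces boron by vinyl with retention and gives 14; the descriptor changes from R to S only because boron ranks below carbon.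

Step 6. The ortho-methoxy group of 12 may hold ruthenium as a stable chelated benzylidene and stall turnover, or a ruthenium hydride may move the terminal double bond of 14 into conjugation and erase the stereocenter. The fallback sets out from 10 and comes back at 15; it forms the C–C bond and the stereocenter together and needs neither 14 nor metathesis. Borylation of 10 (Pd(OAc)2/XPhos, B2(OH)4, KOAc, EtOH, 80 °C) would give (7-methoxy-2,2-dimethyl-2H-chromen-6-yl)boronic acid F6. Suzuki–Miyaura coupling of 10 with (E)-buta-1,3-dien-1-ylboronic acid pinacol ester (Pd(OAc)2/SPhos, K3PO4) would give (E)-6-(buta-1,3-dien-1-yl)-7-methoxy-2,2-dimethyl-2H-chromene F7. Nickel-catalysed enantioselective hydroarylation of F7 with F6 (Ni(cod)2, chiral spiro aminophosphine ligand, MeOH/THF) should place hydrogen on the terminal carbon and the aryl group on C3 of the diene, keeping the E-styrene and giving 15 directly.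

Further compounds
F1 | step 2 | 5-chloro-6-methoxy-2,2-dimethyl-3-methylene-2,3-dihydrobenzofuran | COc1cc2OC(C)(C)C(=C)c2cc1Cl
F2 | step 2 | 6-chloro-7-methoxy-2,2-dimethylchroman-3-one | COc1cc2OC(C)(C)C(=O)Cc2cc1Cl
F3 | step 2 | 6-chloro-7-methoxy-2,2-dimethylchroman-3-ol (racemic) | COc1cc2OC(C)(C)C(O)Cc2cc1Cl
F4 | step 2 | 6-chloro-7-methoxy-2,2-dimethylchroman-3-yl methanesulfonate (racemic) | COc1cc2OC(C)(C)C(OS(C)(=O)=O)Cc2cc1Cl
F5 | step 5 | (R)-2-[1-(7-methoxy-2,2-dimethyl-2H-chromen-6-yl)ethyl]-4,4,5,5-tetramethyl-1,3,2-dioxaborolane | CC1(C)OB(OC1(C)C)[C@H](C)c1cc2C=CC(C)(C)Oc2cc1OC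
F6 | step 6 | (7-methoxy-2,2-dimethyl-2H-chromen-6-yl)boronic acid | COc1cc2OC(C)(C)C=Cc2cc1B(O)O
F7 | step 6 | (E)-6-(buta-1,3-dien-1-yl)-7-methoxy-2,2-dimethyl-2H-chromene | COc1cc2OC(C)(C)C=Cc2cc1/C=C/C=C
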